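Cuts: the C4 formyl group goes back to a diethyl acetal. The benzo ring is then opened at C3a–C7a, C4–C5 and C6–C7, which also opens the cyclopentenone and leaves an acyclic (Z)-enediynone plus acetylene. The enediynone is cut at C1–C7a (acyl–alkynyl), C3–C3a (alkenyl–alkynyl) and C2–C3' (alkenyl–azulenyl).
Enabling feature: of the benzo-ring atoms C3a, C4, C5, C6, C7 and C7a, only C4 (CHO) and C7 (CH3), the neighbours of the fusion atoms, are substituted, and C5 and C6 carry hydrogen. The ring therefore maps onto a 1,6-diyne with CH3 and masked-CHO end caps, tethered by C1(=O)–C2=C3 of the five-membered ring and closed with C2H2. C2 carries azulene C3' from the start.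
Forward order: C2–C3' (rhodium carbene on guaiazulene), C3–C3a (Sonogashira), C1–C7a (Weinreb ketone synthesis), then the five-membered enone ring and the benzene ring form together in one cycloaddition. Both azulene rings come with guaiazulene, and acetal hydrolysis ends the route.
Stereochemistry: the target has no stereocentre. The only stereo-element on the way is the (Z) geometry of C2=C3, which places both alkynes on the same side; it is set by triflation of a chelated enolate and carried on with retention.

Key step: step 7

Numbering: indenone atoms are C1–C7a and azulene atoms are primed. "Guaiazulen-3-yl" means guaiazulene bonded through C3', the free CH of the five-membered ring next to the C4' methyl group (= 3,8-dimethyl-5-(propan-2-yl)azulen-1-yl).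
Assumption: the target is drawn without stereodescriptors, so the hindered C2–C3' axis is treated as configurationally undefined and racemic BINAP is used.

Step 1
Reactants: 1 methyl acetoacetate
Product: 2 methyl 2-diazo-3-oxobutanoate
Conditions: p-ABSA, Et3N, MeCN, 0 °C → rt
Reagents that add atoms: 4-acetamidobenzenesulfonyl azide (p-ABSA), CC(=O)Nc1ccc(cc1)S(=O)(=O)N=[N+]=[N-]
Why: Regitz diazo transfer, in which the amine-generated enolate of the 1,3-dicarbonyl attacks the terminal nitrogen of the sulfonyl azide and the adduct collapses to the diazo compound and the sulfonamide, a routine reaction of acetoacetates.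

Step 2
Reactants: 2 methyl 2-diazo-3-oxobutanoate; 3 guaiazulene
Product: 4 methyl 2-(guaiazulen-3-yl)-3-oxobutanoate (racemic, enolisable)
Conditions: Rh2(OAc)4 (1 mol %), 3 (1.5 equiv), ClCH2CH2Cl, 60 °C, 2 added by syringe pump
Reagents that add atoms: none
Why: Formal aromatic C–H insertion of a rhodium carbene (electrophilic substitution), in which the acceptor–acceptor carbene is attacked by C3', the only unsubstituted nucleophilic position of the five-membered azulene ring, to give a tropylium-stabilised zwitterion that rearomatises by proton transfer, as known for metal-carbene alkylation of azulenes, indoles and pyrroles; the new C2 stereocentre is racemic and is erased in step 3.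

Step 3
Reactants: 4 methyl 2-(guaiazulen-3-yl)-3-oxobutanoate
Product: 6 methyl (2Z)-2-(guaiazulen-3-yl)-3-[(trifluoromethylsulfonyl)oxy]but-2-enoate, via sodium (Z)-enolate 5 (not isolated)
Conditions: NaH, THF, 0 °C; then PhNTf2, 0 °C → rt
Reagents that add atoms: N-phenylbis(trifluoromethanesulfonimide) (PhNTf2), O=S(=O)(N(c1ccccc1)S(=O)(=O)C(F)(F)F)C(F)(F)F; sodium hydride (sodium of 5 only), [Na+].[H-]
Why: Enol triflation of a β-keto ester through its metal chelate, in which sodium in THF bridges the ketone-derived and ester oxygens so that O-sulfonylation by the mild triflyl donor PhNTf2 (preferred to Tf2O to spare the azulene) fixes OTf cis to CO2Me, the (Z) geometry needed later, and any (E) isomer would be removed by chromatography at this stage.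

Step 4
Reactants: 6 methyl (2Z)-2-(guaiazulen-3-yl)-3-[(trifluoromethylsulfonyl)oxy]but-2-enoate; 7 3,3-diethoxyprop-1-yne
Product: 8 methyl (2Z)-6,6-diethoxy-2-(guaiazulen-3-yl)-3-methylhex-2-en-4-ynoate
Conditions: PdCl2(PPh3)2 (3 mol %), CuI (5 mol %), Et3N, THF, rt, degassed
Reagents that add atoms: none
Why: Sonogashira coupling, in which the electron-poor vinyl triflate adds oxidatively to zerovalent palladium at room temperature and couples with the copper acetylide with retention of alkene geometry, while acetal, ester and azulene are inert to the mild amine base.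

Step 5
Reactants: 8 methyl (2Z)-6,6-diethoxy-2-(guaiazulen-3-yl)-3-methylhex-2-en-4-ynoate
Product: 9 (2Z)-6,6-diethoxy-2-(guaiazulen-3-yl)-N-methoxy-N,3-dimethylhex-2-en-4-ynamide
Conditions: MeNH(OMe)·HCl, iPrMgCl, THF, −20 °C; then 8, −20 → 0 °C
Reagents that add atoms: N,O-dimethylhydroxylamine hydrochloride, CNOC.Cl
Why: Weinreb amide synthesis by aminolysis of an ester with a magnesium amide, in which the small and strongly nucleophilic ClMgN(OMe)Me attacks the ester carbonyl at low temperature, the fully substituted β-carbon disfavours conjugate addition, and the non-acidic medium leaves the acetal and the (Z) alkene intact.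

Step 6
Reactants: 9 (2Z)-6,6-diethoxy-2-(guaiazulen-3-yl)-N-methoxy-N,3-dimethylhex-2-en-4-ynamide; 10 1-propynylmagnesium bromide
Product: 12 (5Z)-9,9-diethoxy-5-(guaiazulen-3-yl)-6-methylnon-5-ene-2,7-diyn-4-one, via magnesium hemiaminal chelate 11 (not isolated)
Conditions: 10 (0.5 M in THF), THF, 0 °C → rt; inverse quench into cold aq NH4Cl
Reagents that add atoms: none
Why: Weinreb ketone synthesis, in which the alkynyl Grignard reagent adds only once because the five-membered magnesium chelate 11 persists until the quench, and pouring into cold buffer removes the liberated amine before it can add to the ynone without harming the acetal.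

Step 7
Reactants: 12 (5Z)-9,9-diethoxy-5-(guaiazulen-3-yl)-6-methylnon-5-ene-2,7-diyn-4-one; 13 acetylene
Product: 14 4-(diethoxymethyl)-2-(guaiazulen-3-yl)-3,7-dimethyl-1H-inden-1-one
Conditions: [Rh(cod)2]BF4 (10 mol %), rac-BINAP (10 mol %), pre-activated under H2, CH2Cl2, acetone-free acetylene (1 atm), rt, 12 added by syringe pump
Reagents that add atoms: none
Why: Cationic monovalent rhodium bearing BINAP binds both alkynes of 12 and couples them oxidatively to a rhodacyclopentadiene of trivalent rhodium, which forms C3a–C7a; acetylene then coordinates and inserts into a Rh–C bond, and reductive elimination completes the pair C4–C5 and C6–C7 and returns the catalyst. The closest known reaction type is the rhodium-catalysed (2+2+2) cycloaddition of tethered 1,6-diynes with monoalkynes, acetylene gas included, which is documented for carbonyl-containing tethers and for aryl-bridged diynones that give fluorenones. The five-membered ring closes by intramolecular oxidative coupling of the two inner alkyne carbons across the three-atom tether C1–C2–C3, and the six-membered ring closes by intermolecular insertion of acetylene into the metallacycle followed by C–C reductive elimination, with aromatisation as the driving force. No stereocentre is created, so racemic BINAP suffices, and no regiochemical issue exists because acetylene is symmetric and the CH3 and CH(OEt)2 caps sit on the diyne termini that become C7 and C4. The step needs chemoselectivity for cross-cycloaddition over self-coupling of 12, over attack of the C1 carbonyl oxygen on the cis alkyne and over oligomerisation of acetylene, and it is secured by the fixed (Z) alkene that holds both alkynes on one side for chelation, by the capped alkyne termini that slow self-coupling, by the acetylene-saturated solution and by syringe-pump addition of 12. The acetal keeps the future aldehyde away from rhodium-mediated decarbonylation, and the rhodium centre works at C4 and C7, far from the bulky azulene at C2.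

Step 8
Reactants: 14 4-(diethoxymethyl)-2-(guaiazulen-3-yl)-3,7-dimethyl-1H-inden-1-one
Product: 15 2-(guaiazulen-3-yl)-3,7-dimethyl-1-oxo-1H-indene-4-carbaldehyde (CNP0233877.0)
Conditions: 1 M aq HCl, THF, rt
Reagents that add atoms: water, O
Why: Acid-catalysed acetal hydrolysis, in which protonation and loss of ethanol give a benzylic oxocarbenium ion that water captures, while the dilute acid is too weak to protonate the acceptor-substituted azulene, whose nucleophilic positions C1' and C3' are both blocked against condensation with the new aldehyde.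

Compound list
1 | methyl acetoacetate | CC(=O)CC(=O)OC | starting material
2 | methyl 2-diazo-3-oxobutanoate | CC(=O)C(=[N+]=[N-])C(=O)OC | intermediate
3 | guaiazulene (1,4-dimethyl-7-(propan-2-yl)azulene) | c1cc(C)c2cc(C(C)C)ccc(C)c1-2 | starting material
4 | methyl 2-(guaiazulen-3-yl)-3-oxobutanoate, racemic | CC(=O)C(C(=O)OC)c1cc(C)c2cc(C(C)C)ccc(C)c1-2 | intermediate
5 | sodium (Z)-enolate of 4, oxygen cis to the ester, not isolated | C/C([O-])=C(/C(=O)OC)c1cc(C)c2cc(C(C)C)ccc(C)c1-2.[Na+] | intermediate
6 | methyl (2Z)-2-(guaiazulen-3-yl)-3-[(trifluoromethylsulfonyl)oxy]but-2-enoate | C/C(OS(=O)(=O)C(F)(F)F)=C(/C(=O)OC)c1cc(C)c2cc(C(C)C)ccc(C)c1-2 | intermediate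
7 | 3,3-diethoxyprop-1-yne | C#CC(OCC)OCC | starting material
8 | methyl (2Z)-6,6-diethoxy-2-(guaiazulen-3-yl)-3-methylhex-2-en-4-ynoate | C/C(C#CC(OCC)OCC)=C(/C(=O)OC)c1cc(C)c2cc(C(C)C)ccc(C)c1-2 | intermediate
9 | (2Z)-6,6-diethoxy-2-(guaiazulen-3-yl)-N-methoxy-N,3-dimethylhex-2-en-4-ynamide | C/C(C#CC(OCC)OCC)=C(/C(=O)N(C)OC)c1cc(C)c2cc(C(C)C)ccc(C)c1-2 | intermediate
10 | 1-propynylmagnesium bromide | CC#C[Mg]Br | starting material
11 | bromomagnesium alkoxide of the tetrahedral adduct of 10 to 9 (chelated hemiaminal, racemic), not isolated | C/C(C#CC(OCC)OCC)=C(/C(O[Mg]Br)(C#CC)N(C)OC)c1cc(C)c2cc(C(C)C)ccc(C)c1-2 | intermediate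
12 | (5Z)-9,9-diethoxy-5-(guaiazulen-3-yl)-6-methylnon-5-ene-2,7-diyn-4-one | CC#CC(=O)/C(=C(/C)C#CC(OCC)OCC)c1cc(C)c2cc(C(C)C)ccc(C)c1-2 | intermediate
13 | acetylene | C#C | starting material
14 | 4-(diethoxymethyl)-2-(guaiazulen-3-yl)-3,7-dimethyl-1H-inden-1-one | CCOC(OCC)c1ccc(C)c2c1C(C)=C(c1cc(C)c3cc(C(C)C)ccc(C)c1-3)C2=O | intermediate
15 | 2-(guaiazulen-3-yl)-3,7-dimethyl-1-oxo-1H-indene-4-carbaldehyde (CNP0233877.0) | CC1=C(c2cc(C)c3cc(C(C)C)ccc(C)c2-3)C(=O)c2c(C)ccc(C=O)c21 | target

Total step count: 8. Longest linear sequence: 8 steps (1 → 15). Compounds 3, 7, 10 and 13 are bought and enter directly.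

Steps most likely to fail

First risk, step 7. Three processes may outrun capture of the metallacycle by acetylene:
- attack of the C1 carbonyl oxygen on the rhodium-activated cis alkyne (cycloisomerisation along the furyl carbene path);
- binding of the cationic catalyst by the electron-rich azulene;
- self-coupling of the diyne.

The fallback takes the carbonyl group out of play during the cycloaddition while forming the same three bonds. Setting out from 12, 1,2-reduction with DIBAL-H (toluene, −78 °C) should give racemic (5Z)-9,9-diethoxy-5-(guaiazulen-3-yl)-6-methylnon-5-ene-2,7-diyn-4-ol F1. TBSCl and imidazole in DMF convert it into tert-butyl{[(5Z)-9,9-diethoxy-5-(guaiazulen-3-yl)-6-methylnon-5-ene-2,7-diyn-4-yl]oxy}dimethylsilane F2. Cycloaddition with acetylene under neutral RhCl(PPh3)3 in toluene then gives tert-butyl{[4-(diethoxymethyl)-2-(guaiazulen-3-yl)-3,7-dimethyl-1H-inden-1-yl]oxy}dimethylsilane F3. TBAF buffered with AcOH frees 4-(diethoxymethyl)-2-(guaiazulen-3-yl)-3,7-dimethyl-1H-inden-1-ol F4, and MnO2 in CH2Cl2 oxidises this benzylic, allylic alcohol. The route is rejoined at 14.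

Second risk, step 5. Acyl substitution at the crowded ester carbonyl, flanked by the twisted azulene and a fully substituted alkene, may be slow. Conjugate 1,6-addition of the magnesium amide to the enyne ester, or erosion of the alkene geometry, could then take over. The fallback replaces acyl substitution by a redox detour. Setting out from 8, DIBAL-H (CH2Cl2, −78 °C) should give (2Z)-6,6-diethoxy-2-(guaiazulen-3-yl)-3-methylhex-2-en-4-yn-1-ol F5. MnO2 (CH2Cl2, rt) gives (2Z)-6,6-diethoxy-2-(guaiazulen-3-yl)-3-methylhex-2-en-4-ynal F6. Addition of 10 (THF, −78 °C) to the unhindered aldehyde gives (5Z)-9,9-diethoxy-5-(guaiazulen-3-yl)-6-methylnon-5-ene-2,7-diyn-4-ol F1, and Dess–Martin periodinane with NaHCO3 oxidises it. The route is rejoined at 12.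

Third risk, step 2. The carbene may be consumed in ways other than substitution at the crowded C3':
- cyclopropanation and ring expansion at the seven-membered ring;
- insertion at the C4' methyl group;
- Wolff rearrangement and dimerisation.

The fallback builds C2–C3' by classical electrophilic substitution. Setting out from 3, uncatalysed Friedel–Crafts acylation with methyl chlorooxoacetate (CH2Cl2, 0 °C) should give methyl 2-(guaiazulen-3-yl)-2-oxoacetate F7. NaBH4 with BF3·OEt2, the established deoxygenation of 1-acylazulenes to 1-alkylazulenes, gives methyl 2-(guaiazulen-3-yl)acetate F8. Crossed Claisen acetylation of its lithium enolate (LiHMDS, THF, −78 °C, then 1-acetylimidazole) rejoins the route at 4, and steps 1 and 2 are then not needed.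

Further compounds
F1 | step 7 | (5Z)-9,9-diethoxy-5-(guaiazulen-3-yl)-6-methylnon-5-ene-2,7-diyn-4-ol, racemic | CC#CC(O)/C(=C(/C)C#CC(OCC)OCC)c1cc(C)c2cc(C(C)C)ccc(C)c1-2
F2 | step 7 | tert-butyl{[(5Z)-9,9-diethoxy-5-(guaiazulen-3-yl)-6-methylnon-5-ene-2,7-diyn-4-yl]oxy}dimethylsilane, racemic | CC#CC(O[Si](C)(C)C(C)(C)C)/C(=C(/C)C#CC(OCC)OCC)c1cc(C)c2cc(C(C)C)ccc(C)c1-2
F3 | step 7 | tert-butyl{[4-(diethoxymethyl)-2-(guaiazulen-3-yl)-3,7-dimethyl-1H-inden-1-yl]oxy}dimethylsilane, racemic | CCOC(OCC)c1ccc(C)c2c1C(C)=C(c1cc(C)c3cc(C(C)C)ccc(C)c1-3)C2O[Si](C)(C)C(C)(C)C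
F4 | step 7 | 4-(diethoxymethyl)-2-(guaiazulen-3-yl)-3,7-dimethyl-1H-inden-1-ol, racemic | CCOC(OCC)c1ccc(C)c2c1C(C)=C(c1cc(C)c3cc(C(C)C)ccc(C)c1-3)C2O
F5 | step 5 | (2Z)-6,6-diethoxy-2-(guaiazulen-3-yl)-3-methylhex-2-en-4-yn-1-ol | C/C(C#CC(OCC)OCC)=C(/CO)c1cc(C)c2cc(C(C)C)ccc(C)c1-2
F6 | step 5 | (2Z)-6,6-diethoxy-2-(guaiazulen-3-yl)-3-methylhex-2-en-4-ynal | C/C(C#CC(OCC)OCC)=C(/C=O)c1cc(C)c2cc(C(C)C)ccc(C)c1-2
F7 | step 2 | methyl 2-(guaiazulen-3-yl)-2-oxoacetate | COC(=O)C(=O)c1cc(C)c2cc(C(C)C)ccc(C)c1-2
F8 | step 2 | methyl 2-(guaiazulen-3-yl)acetate | COC(=O)Cc1cc(C)c2cc(C(C)C)ccc(C)c1-2
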